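**Strategy.** Ring C (O1, C2, C3, C4, C4a, C8a) is divided into the C2–C3–C4 cinnamoyl arm of ring B and the O1–C8a–C4a phenol edge of ring A. In one flask the magnesium phenolate of a bis-silylated 2-prenylphloroglucinol is acylated at its ortho carbon by the ring B cinnamoyl chloride (C4–C4a). The 2'-hydroxychalcone so formed is closed by a cinchona thiourea in an enantioselective oxa-Michael addition (O1–C2) that sets C2. The step exploits that O1 is the only free hydroxyl on ring A and that C8 already bears the prenyl group, which leaves C4a as its only open ortho carbon.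

Key step: step 7

The pseudoenantiomer of the cinchona 9-epi-amino thiourea that leads to 2S is chosen by trial.

Abbreviations: TBS = tert-butyldimethylsilyl; MTBSTFA = N-methyl-N-(tert-butyldimethylsilyl)trifluoroacetamide.

Step 1
Reactants: 1 phloroglucinol; 2 prenyl bromide (1-bromo-3-methylbut-2-ene)
Product: 3 2-prenylphloroglucinol [2-(3-methylbut-2-enyl)benzene-1,3,5-triol]
Conditions: 1 (excess), KOH (1 equiv to 2), H2O, 0 °C to rt
Reagents that add atoms: none
Why: C-alkylation of the enolate-like phloroglucinolate in water (phenolate C-prenylation), in which the three ring CH positions are equivalent, so only the degree of alkylation has to be held down by the excess of 1.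

Step 2
Reactants: 3 2-prenylphloroglucinol
Product: 4 3,5-bis(TBS-oxy)-2-(3-methylbut-2-enyl)phenol (free hydroxyl ortho to the prenyl group)
Conditions: TBSCl (2 equiv), imidazole, DMF, 0 °C
Reagents that add atoms: TBSCl, CC(C)(C)[Si](C)(C)Cl
Why: Sterically graded O-silylation, in which the hydroxyl para to the prenyl group reacts first, the two remaining hydroxyls are equivalent so the second silylation gives one constitution, and the last hydroxyl, pressed against the buttressed prenyl chain, should react distinctly more slowly.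

Step 3
Reactants: 5 2,4-dihydroxybenzaldehyde; 2 prenyl bromide
Product: 6 2-hydroxy-4-(3-methylbut-2-enyloxy)benzaldehyde
Conditions: K2CO3 (1 equiv), acetone, reflux
Reagents that add atoms: none
Why: Williamson ether synthesis that is selective for the 4-hydroxyl because the 2-hydroxyl is tied up in a hydrogen bond to the aldehyde.

Step 4
Reactants: 6 2-hydroxy-4-(3-methylbut-2-enyloxy)benzaldehyde
Product: 7 2-(TBS-oxy)-4-(3-methylbut-2-enyloxy)benzaldehyde
Conditions: TBSCl, imidazole, DMF, rt
Reagents that add atoms: TBSCl, CC(C)(C)[Si](C)(C)Cl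
Why: Imidazole-promoted silylation of the phenol, whose bulky silyl ether also shields C3 for the next step.

Step 5
Reactants: 7 2-(TBS-oxy)-4-(3-methylbut-2-enyloxy)benzaldehyde
Product: 9 2,4-bis(TBS-oxy)-5-(2-methylbut-3-en-2-yl)benzaldehyde, via phenol 8 (not isolated)
Conditions: MTBSTFA (1.5 equiv), PhNEt2, 190 °C, sealed tube
Reagents that add atoms: MTBSTFA, CN([Si](C)(C)C(C)(C)C)C(=O)C(F)(F)F
Why: Aromatic Claisen rearrangement ([3,3]-sigmatropic with allyl inversion, so the O-prenyl group arrives as the C-bound 1,1-dimethylallyl group) should go to C5 because C3 is flanked by two oxygen substituents, and silylation of phenol 8 as it forms blocks the abnormal Claisen and cyclisation pathways.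

Step 6
Reactants: 9 2,4-bis(TBS-oxy)-5-(2-methylbut-3-en-2-yl)benzaldehyde; 10 diethylphosphonoacetic acid
Product: 11 (E)-3-[2,4-bis(TBS-oxy)-5-(2-methylbut-3-en-2-yl)phenyl]prop-2-enoic acid
Conditions: 10, n-BuLi (2 equiv), THF, −78 °C, then 9, −78 °C to rt; cold 0.5 M HCl work-up
Reagents that add atoms: none
Why: Horner–Wadsworth–Emmons olefination with the dianion of the phosphonoacetic acid should give the E-cinnamic acid directly, so that no ester hydrolysis endangers the aryl silyl ethers.

Step 7
Reactants: 11 (E)-cinnamic acid of ring B; 4 3,5-bis(TBS-oxy)-2-(3-methylbut-2-enyl)phenol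
Product: 15 (2S)-5,7-bis(TBS-oxy)-2-[2,4-bis(TBS-oxy)-5-(2-methylbut-3-en-2-yl)phenyl]-8-(3-methylbut-2-enyl)chroman-4-one, via acid chloride 12 (not isolated), via magnesium phenolate 13 (not isolated), via chalcone 14 (not isolated)
Conditions: (a) 11, (COCl)2, cat. DMF, CH2Cl2, 0 °C, argon sweep, concentrate; (b) 4 (2 equiv, the second as proton acceptor, recovered), EtMgBr (2 equiv), Et2O/toluene, 0 °C, then 12 in toluene, 0 °C to rt; (c) AcOH (1 equiv), 1,4-dioxane (precipitates the magnesium salts), then the N-[3,5-bis(trifluoromethyl)phenyl]thiourea of 9-amino-9-deoxy-9-epi-quinidine or 9-amino-9-deoxy-9-epi-quinine (20 mol %, as the single pseudoenantiomer that leads to (2S)-15), toluene, 0 °C to rt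
Reagents that add atoms: oxalyl chloride, O=C(Cl)C(=O)Cl (chlorine of 12); ethylmagnesium bromide, CC[Mg]Br (magnesium and bromine of 13); no reagent atom remains in 15
Why: The magnesium of phenolate 13 binds the carbonyl oxygen of 12 and delivers the acyl carbon through a six-membered chelate to the only open ortho carbon (the future C4a), a metal-phenolate-templated Friedel–Crafts ortho-acylation known for cinnamoyl chlorides, which gives the chelated 2'-hydroxychalcone 14 after rearomatisation. Once the chelate is protonated and the magnesium salts are precipitated, the bifunctional cinchona thiourea closes ring C by intramolecular oxa-Michael addition (6-endo-trig), the known organocatalytic chalcone-to-flavanone cyclisation that mimics chalcone isomerase. C2 is the only new stereocentre and is controlled by the catalyst: the thiourea hydrogen-bonds the C4 carbonyl while the quinuclidine nitrogen takes the O1 proton, so that with the chosen pseudoenantiomer O1 should add to the Si face of C2 and give 2S. The step needs C- over O-acylation, C4a over the carbon between the two silyloxy groups, and the 8-prenyl rather than the 6-prenyl mode of closure; the non-coordinating solvent and the chelate secure the first two, and the third is fixed because O1 is the only free hydroxyl of 4 and its other ortho position carries the prenyl group. The peri 5-silyloxy group twists the aroyl unit of 14 out of conjugation, which should make closure strongly favourable and slow the retro-reaction that would erode enantiopurity, and no strong acid meets the prenylphenol, so the prenyl, 1,1-dimethylallyl and silyl groups should survive.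

Step 8
Reactants: 15 (2S)-tetrakis-TBS flavanone
Product: 16 AChE-IN-17, (2S)-2-[2,4-dihydroxy-5-(2-methylbut-3-en-2-yl)phenyl]-5,7-dihydroxy-8-(3-methylbut-2-enyl)chroman-4-one
Conditions: HF·pyridine, pyridine/THF, 0 °C to rt
Reagents that add atoms: none
Why: Fluoride-driven cleavage of the four aryl silyl ethers in a weakly acidic pyridine buffer, where no phenoxide forms, so that retro-oxa-Michael ring opening (racemisation of C2) and acid-induced cyclisation of the two C5 side chains onto neighbouring phenols should both be avoided.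

**Compound list**

1 | phloroglucinol | Oc1cc(O)cc(O)c1 | starting material
2 | prenyl bromide | CC(C)=CCBr | starting material
3 | 2-(3-methylbut-2-enyl)benzene-1,3,5-triol | CC(C)=CCc1c(O)cc(O)cc1O | intermediate
4 | 3,5-bis(TBS-oxy)-2-(3-methylbut-2-enyl)phenol | CC(C)=CCc1c(O)cc(O[Si](C)(C)C(C)(C)C)cc1O[Si](C)(C)C(C)(C)C | intermediate
5 | 2,4-dihydroxybenzaldehyde | O=Cc1ccc(O)cc1O | starting material
6 | 2-hydroxy-4-(3-methylbut-2-enyloxy)benzaldehyde | O=Cc1ccc(OCC=C(C)C)cc1O | intermediate
7 | 2-(TBS-oxy)-4-(3-methylbut-2-enyloxy)benzaldehyde | O=Cc1ccc(OCC=C(C)C)cc1O[Si](C)(C)C(C)(C)C | intermediate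
8 | 2-(TBS-oxy)-4-hydroxy-5-(2-methylbut-3-en-2-yl)benzaldehyde (not isolated) | C=CC(C)(C)c1cc(C=O)c(O[Si](C)(C)C(C)(C)C)cc1O | intermediate
9 | 2,4-bis(TBS-oxy)-5-(2-methylbut-3-en-2-yl)benzaldehyde | C=CC(C)(C)c1cc(C=O)c(O[Si](C)(C)C(C)(C)C)cc1O[Si](C)(C)C(C)(C)C | intermediate
10 | diethylphosphonoacetic acid | CCOP(=O)(CC(=O)O)OCC | starting material
11 | (E)-3-[2,4-bis(TBS-oxy)-5-(2-methylbut-3-en-2-yl)phenyl]prop-2-enoic acid | C=CC(C)(C)c1cc(/C=C/C(=O)O)c(O[Si](C)(C)C(C)(C)C)cc1O[Si](C)(C)C(C)(C)C | intermediate
12 | (E)-3-[2,4-bis(TBS-oxy)-5-(2-methylbut-3-en-2-yl)phenyl]prop-2-enoyl chloride (not isolated) | C=CC(C)(C)c1cc(/C=C/C(=O)Cl)c(O[Si](C)(C)C(C)(C)C)cc1O[Si](C)(C)C(C)(C)C | intermediate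
13 | bromomagnesium phenolate of 4 (not isolated) | CC(C)=CCc1c(O[Mg]Br)cc(O[Si](C)(C)C(C)(C)C)cc1O[Si](C)(C)C(C)(C)C | intermediate
14 | (E)-2'-hydroxy-2,4,4',6'-tetrakis(TBS-oxy)-3'-prenyl-5-(1,1-dimethylallyl)chalcone (not isolated) | C=CC(C)(C)c1cc(/C=C/C(=O)c2c(O)c(CC=C(C)C)c(O[Si](C)(C)C(C)(C)C)cc2O[Si](C)(C)C(C)(C)C)c(O[Si](C)(C)C(C)(C)C)cc1O[Si](C)(C)C(C)(C)C | intermediate
15 | (2S)-5,7-bis(TBS-oxy)-2-[2,4-bis(TBS-oxy)-5-(2-methylbut-3-en-2-yl)phenyl]-8-(3-methylbut-2-enyl)chroman-4-one | C=CC(C)(C)c1cc([C@@H]2CC(=O)c3c(O[Si](C)(C)C(C)(C)C)cc(O[Si](C)(C)C(C)(C)C)c(CC=C(C)C)c3O2)c(O[Si](C)(C)C(C)(C)C)cc1O[Si](C)(C)C(C)(C)C | intermediate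
16 | AChE-IN-17, (2S)-2-[2,4-dihydroxy-5-(2-methylbut-3-en-2-yl)phenyl]-5,7-dihydroxy-8-(3-methylbut-2-enyl)chroman-4-one | C=CC(C)(C)c1cc([C@@H]2CC(=O)c3c(O)cc(O)c(CC=C(C)C)c3O2)c(O)cc1O | target

**Total step count:** 8. **Longest linear sequence:** 6 steps (5 → 6 → 7 → 9 → 11 → 15 → 16).

**Steps most likely to fail**

1. Step 7.
   - What may go wrong: acylation at oxygen instead of carbon, or poor facial selectivity because an uncatalysed or salt-promoted ring closure competes with the catalysed one.
   - Fallback: the two bonds are made one at a time and the enantiomers are separated kinetically. It sets out from 4 and 11.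
   - Steglich esterification (DCC, DMAP, CH2Cl2) gives the aryl cinnamate F1.
   - Photo-Fries rearrangement (300 nm, benzene) moves the acyl group to the free ortho carbon and gives 14, now isolated.
   - Catalytic DBU in toluene closes it to the racemic flavanone F2.
   - Asymmetric transfer hydrogenation with RuCl(p-cymene)[(R,R)-TsDPEN] in HCO2H/Et3N, stopped near half conversion, should reduce the matched 2R ketone to the cis-(2R,4R)-flavan-4-ol F3. It should leave the 2S ketone, so the route is rejoined at 15.

2. Step 5.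
   - What may go wrong: migration to C3, loss of the prenyl group by ionisation, or further rearrangement of the ortho-(1,1-dimethylallyl)phenol before it is silylated.
   - Fallback: cross-coupling instead of a sigmatropic shift. It sets out from 5 and replaces steps 3 to 5.
   - Bromination (Br2, AcOH) gives 5-bromo-2,4-dihydroxybenzaldehyde F4.
   - TBSCl and imidazole in DMF give the bis-silyl ether F5.
   - A ligand-controlled γ-selective Suzuki–Miyaura coupling joins the tertiary allyl carbon to C5. It uses prenylboronic acid pinacol ester, Pd(OAc)2, a bulky dialkylbiarylphosphine and K3PO4 in THF/H2O at 40 °C. It comes back to the route at 9.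

3. Step 2.
   - What may go wrong: poor discrimination between the hydroxyl groups, giving mixtures of under- and over-silylated material.
   - Fallback: the free hydroxyl is defined by a rearrangement instead of by rate differences. It sets out from 1 and replaces steps 1 and 2.
   - TBSCl (2 equiv) and imidazole give 3,5-bis(TBS-oxy)phenol F6, where all hydroxyls are equivalent at the start.
   - O-allylation with tert-butyl 2-methylbut-3-en-2-yl carbonate and Pd(PPh3)4 in THF gives the 1,1-dimethylallyl aryl ether F7.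
   - Aromatic Claisen rearrangement (toluene, 110 °C) delivers the prenyl group to one of two equivalent ortho carbons. It frees exactly the hydroxyl next to it, which comes back to the route at 4.

Further compounds
F1 | step 7 | 3,5-bis(TBS-oxy)-2-(3-methylbut-2-enyl)phenyl (E)-3-[2,4-bis(TBS-oxy)-5-(2-methylbut-3-en-2-yl)phenyl]prop-2-enoate | C=CC(C)(C)c1cc(/C=C/C(=O)Oc2cc(O[Si](C)(C)C(C)(C)C)cc(O[Si](C)(C)C(C)(C)C)c2CC=C(C)C)c(O[Si](C)(C)C(C)(C)C)cc1O[Si](C)(C)C(C)(C)C
F2 | step 7 | racemic tetrakis-TBS flavanone (racemate of 15) | C=CC(C)(C)c1cc(C2CC(=O)c3c(O[Si](C)(C)C(C)(C)C)cc(O[Si](C)(C)C(C)(C)C)c(CC=C(C)C)c3O2)c(O[Si](C)(C)C(C)(C)C)cc1O[Si](C)(C)C(C)(C)C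
F3 | step 7 | cis-(2R,4R)-tetrakis-TBS flavan-4-ol | C=CC(C)(C)c1cc([C@H]2C[C@@H](O)c3c(O[Si](C)(C)C(C)(C)C)cc(O[Si](C)(C)C(C)(C)C)c(CC=C(C)C)c3O2)c(O[Si](C)(C)C(C)(C)C)cc1O[Si](C)(C)C(C)(C)C
F4 | step 5 | 5-bromo-2,4-dihydroxybenzaldehyde | O=Cc1cc(Br)c(O)cc1O
F5 | step 5 | 5-bromo-2,4-bis(TBS-oxy)benzaldehyde | O=Cc1cc(Br)c(O[Si](C)(C)C(C)(C)C)cc1O[Si](C)(C)C(C)(C)C
F6 | step 2 | 3,5-bis(TBS-oxy)phenol | Oc1cc(O[Si](C)(C)C(C)(C)C)cc(O[Si](C)(C)C(C)(C)C)c1
F7 | step 2 | 1,3-bis(TBS-oxy)-5-(2-methylbut-3-en-2-yloxy)benzene | C=CC(C)(C)Oc1cc(O[Si](C)(C)C(C)(C)C)cc(O[Si](C)(C)C(C)(C)C)c1
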